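**Assumption:** (+)-genipin (commercial, from Gardenia) is an acceptable starting material; its C1, C5 and C9 configurations (iridoid numbering, used throughout) are those of the target, so this is a chiral-pool route. Nothing here has been run; conditions are proposed by analogy.

## Retrosynthetic overview

1. Both rings and the C1/C5/C9 stereocentres come intact from genipin; no ring is constructed, only a transient oxirane.
2. C7–OAc / C8–OH / C10–OH ⇐ C7-selective, inverting acetolysis of a 7α,8α-epoxy alcohol ⇐ Sharpless epoxidation of the C10 allylic alcohol.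
3. C1 and C11 isovalerates ⇐ one double acylation of a lactol/allylic diol ⇐ DIBAL reduction of the C11 methyl ester.
4. Protecting groups: C10 as TBS (robust), C1 as TES (removed first).
5. Order: silylate C10, silylate C1, reduce, unmask C1, bis-acylate, unmask C10, epoxidise, open.

## Route

**Step 1**
Reactants: 1, (+)-genipin
Product: 2, 10-O-TBS-genipin
Conditions: TBSCl (1.1 equiv), imidazole, DMF, 0 °C
Reagents that add atoms: tert-butyldimethylsilyl chloride, CC(C)(C)[Si](C)(C)Cl
Why: Selective silyl ether formation; the primary allylic OH reacts much faster than the hindered lactol OH, and no stereocentre is touched.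

**Step 2**
Reactants: 2, 10-O-TBS-genipin
Product: 3, 1β-O-TES-10-O-TBS-genipin
Conditions: TESCl, imidazole, DMAP (cat.), CH2Cl2, 0 °C
Reagents that add atoms: chlorotriethylsilane, CC[Si](Cl)(CC)CC
Why: Silylation of the hemiacetal OH blocks lactol ring-opening and over-reduction in step 3; the anomer ratio is irrelevant because C1 is re-set in step 5.

**Step 3**
Reactants: 3, 1β-O-TES-10-O-TBS-genipin
Product: 4, C11 primary allylic alcohol (CO2Me → CH2OH), silyl groups intact
Conditions: DIBAL-H (2.5 equiv), CH2Cl2, −78 °C; Rochelle salt work-up; Et3N-deactivated silica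
Reagents that add atoms: none
Why: DIBAL 1,2-reduction of the β-alkoxyacrylate ester to the allylic alcohol; silyl ethers and the C7=C8 alkene are inert and no stereocentre changes.

**Step 4**
Reactants: 4, C11 alcohol
Product: 5, lactol diol (C1-OH, C11-OH free; C10-OTBS retained)
Conditions: TBAF/AcOH (1:1, 1.1 equiv), THF, −20 °C, short reaction time; use crude and cold
Reagents that add atoms: none
Why: Selective desilylation; the anomeric TES ether (lactolate leaving group, less bulky silyl) cleaves much faster than the primary TBS ether under buffered fluoride.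

**Step 5**
Reactants: 5, lactol diol
Product: 6, 1β,11-di-O-isovaleryl-10-O-TBS compound
Conditions: isovaleric anhydride (3 equiv), Et3N, DMAP (cat.), CH2Cl2, −20 → 0 °C
Reagents that add atoms: 3-methylbutanoic anhydride, CC(C)CC(=O)OC(=O)CC(C)C (two acyl groups)
Why: DMAP-catalysed acylation of the primary allylic OH and the lactol OH; the lactol equilibrates under base and is trapped as the favoured β-ester (1S, H-1/H-9 trans), the configuration of natural valepotriates.

**Step 6**
Reactants: 6, bis-isovalerate TBS ether
Product: 7, 1β,11-di-O-isovaleryl C10 allylic alcohol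
Conditions: HF·pyridine, excess pyridine, THF, 0 °C → rt; NaHCO3 quench
Reagents that add atoms: none
Why: Buffered fluoride desilylation is non-basic, so the acyl acetal and allylic ester survive and no acyl migration is induced.

**Step 7**
Reactants: 7, C10 allylic alcohol
Product: 8, 7α,8α-epoxy alcohol (7R,8R)
Conditions: Ti(OiPr)4 (10 mol %), D-(−)-diethyl tartrate (12 mol %), anhydrous TBHP (2 equiv), 4 Å MS, CH2Cl2, −20 °C
Reagents that add atoms: tert-butyl hydroperoxide, CC(C)(C)OO (one O)
Why: Katsuki–Sharpless asymmetric epoxidation, selective for the Ti-bound allylic alcohol over the non-coordinating enol ether. D-(−)-DET gives the (R,R) epoxy alcohol (opposite to the (2S,3S) sense L-(+)-DET gives with E-allylic alcohols such as geraniol), which here places O on the α-face, anti to H-5/H-9.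

**Step 8**
Reactants: 8, 7α,8α-epoxy alcohol
Product: 9, target
Conditions: Ti(OiPr)4 (1.5 equiv), AcOH (2 equiv), CH2Cl2, 0 °C → rt; cold aqueous tartaric acid quench
Reagents that add atoms: acetic acid, CC(=O)O
Why: Caron–Sharpless Ti-chelation-controlled C3-selective opening of a 2,3-epoxy alcohol by a carboxylic acid. Acetate attacks C7 by SN2 from the convex β-face (inversion → 7β-OAc, 7S), while the epoxide oxygen stays on C8 as the 8α-OH (8R) and C10-OH remains free.

## Compound list

1 | (+)-Genipin, methyl (1R,4aS,7aS)-1-hydroxy-7-(hydroxymethyl)-1,4a,5,7a-tetrahydrocyclopenta[c]pyran-4-carboxylate | OCC1=CC[C@@H]2C(C(=O)OC)=CO[C@@H](O)[C@H]12 | starting material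

2 | 10-O-TBS-genipin (1β-OH) | CC(C)(C)[Si](C)(C)OCC1=CC[C@@H]2C(C(=O)OC)=CO[C@@H](O)[C@H]12 | intermediate

3 | 1β-O-TES-10-O-TBS-genipin | CC(C)(C)[Si](C)(C)OCC1=CC[C@@H]2C(C(=O)OC)=CO[C@@H](O[Si](CC)(CC)CC)[C@H]12 | intermediate

4 | [(1S,4aS,7aS)-7-(TBSO-methyl)-1-(triethylsilyloxy)-1,4a,5,7a-tetrahydrocyclopenta[c]pyran-4-yl]methanol | CC(C)(C)[Si](C)(C)OCC1=CC[C@@H]2C(CO)=CO[C@@H](O[Si](CC)(CC)CC)[C@H]12 | intermediate

5 | (4aS,7aS)-7-(TBSO-methyl)-4-(hydroxymethyl)-1,4a,5,7a-tetrahydrocyclopenta[c]pyran-1-ol (lactol, β-OH major) | CC(C)(C)[Si](C)(C)OCC1=CC[C@@H]2C(CO)=CO[C@@H](O)[C@H]12 | intermediate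

6 | (1S,4aS,7aS)-7-(TBSO-methyl)-4-[(3-methylbutanoyloxy)methyl]-1,4a,5,7a-tetrahydrocyclopenta[c]pyran-1-yl 3-methylbutanoate | CC(C)(C)[Si](C)(C)OCC1=CC[C@@H]2C(COC(=O)CC(C)C)=CO[C@@H](OC(=O)CC(C)C)[C@H]12 | intermediate

7 | (1S,4aS,7aS)-7-(hydroxymethyl)-4-[(3-methylbutanoyloxy)methyl]-1,4a,5,7a-tetrahydrocyclopenta[c]pyran-1-yl 3-methylbutanoate | OCC1=CC[C@@H]2C(COC(=O)CC(C)C)=CO[C@@H](OC(=O)CC(C)C)[C@H]12 | intermediate

8 | 7α,8α-Epoxide of 7 (7R,8R; C10-OH free, C10 on the β-face) | O1[C@@H]2C[C@@H]3C(COC(=O)CC(C)C)=CO[C@@H](OC(=O)CC(C)C)[C@@H]3[C@]12CO | intermediate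

9 | (1S,4aS,6S,7R,7aS)-6-acetoxy-7-hydroxy-7-(hydroxymethyl)-4-[(3-methylbutanoyloxy)methyl]-1,4a,5,6,7,7a-hexahydrocyclopenta[c]pyran-1-yl 3-methylbutanoate | CC(=O)O[C@H]1C[C@@H]2C(COC(=O)CC(C)C)=CO[C@@H](OC(=O)CC(C)C)[C@@H]2[C@@]1(O)CO | target

## Totals

Total steps: 8. Longest linear sequence: 8 (fully linear from genipin).

## Three steps most likely to fail

1. **Step 8.** The tertiary C8 may open instead of C7, the Lewis acid may damage the acyl acetal, or acetyl may migrate from O7 to O10. Fallback: invert C8 instead of C7. Use L-(+)-DET in step 7 to make the 7β,8β-epoxide, open it with water at the tertiary carbon (mild acid, anti) to the same 7β,8α,10-triol, then 10-O-TBS, 7-O-acetylation (the tertiary OH is inert) and HF·pyridine.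

2. **Step 7.** The electron-rich C3=C4 enol ether may be oxidised, the α-face delivery may be a mismatched case, or the 2-substituted epoxy alcohol may not survive. Fallback: epoxidise at the ester stage. Run the Sharpless epoxidation on genipin (1) itself, where C3=C4 is a deactivated vinylogous carbonate, then silylate C10 and C1 and carry the epoxide through DIBAL (−78 °C) and the acylations, opening it last.

3. **Steps 4–5.** The free lactol diol 5 is a labile iridoid aglycone (ring-opening and elimination), and the C1 acylation may give α/β mixtures. Fallback: never liberate the lactol. Acylate C11-OH of 4 first, then convert the anomeric TES ether directly to the ester by fluoride-triggered desilylation in the presence of isovaleric anhydride, trapping the lactolate in situ.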